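## Retrosynthesis (overview)
- The target is 8′-hydroxylariciresinol. Removing both phenolic benzyl groups and reducing the C9 CH2OH back to an aldehyde gives a 3-hydroxy-THF-4-carbaldehyde (**9**).
- **9** is cut at the C7–O bond and the C8–C8′ bond. This gives the cinnamaldehyde **3** and the α-hydroxy ketone **7** (ArCH2COCH2OH). One amine-catalysed oxa-Michael/intramolecular aldol cascade forms the only ring and all three stereocentres.
- **7** comes from arylacetic acid **4** via diazoketone **6**. **3** comes from aldehyde **1** by Wittig olefination.

Assumptions: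
- The (R)-diarylprolinol silyl ether directs oxa-Michael attack to the face that gives 7R, by analogy with Si-face β-additions to cinnamaldehyde iminium ions (the (S)-catalyst gives the 7S series).
- The 7,8-trans ring closure is assumed, and any 8′-epimer is removed by chromatography at the diol stage (**10**).

## Route

**Step 1**
Reactants: **1** 4-benzyloxy-3-methoxybenzaldehyde; **2** (triphenylphosphoranylidene)acetaldehyde
Product: **3** (E)-3-(4-benzyloxy-3-methoxyphenyl)propenal
Conditions: PhMe, 80 °C, 16 h
Reagents that add atoms: none beyond the numbered reactants (the CH–CHO unit comes from **2**, O=CC=P(c1ccccc1)(c1ccccc1)c1ccccc1)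
Why: Wittig olefination of an aldehyde with a stabilised ylide gives the E-enal selectively.

**Step 2**
Reactants: **4** 4-benzyloxy-3-methoxyphenylacetic acid; **5** trimethylsilyldiazomethane
Product: **6** 1-diazo-3-(4-benzyloxy-3-methoxyphenyl)propan-2-one
Conditions: (COCl)2, cat. DMF, CH2Cl2, 0 °C→rt, then evaporate; **5** (2.2 equiv), MeCN/hexane, 0 °C→rt, 12 h
Reagents that add atoms: TMSCHN2, C[Si](C)(C)C=[N+]=[N-]
Why: The acid chloride acylates the diazomethane equivalent, and the second equivalent of **5** takes up the HCl released (the Arndt–Eistert first half). This gives the diazomethyl ketone with TMSCl as the by-product.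

**Step 3**
Reactant: **6**
Product: **7** 1-(4-benzyloxy-3-methoxyphenyl)-3-hydroxypropan-2-one
Conditions: 10% aq. H2SO4, dioxane, 50 °C, 2 h
Reagents that add atoms: water, O
Why: Protonation of the diazoketone gives a diazonium ion that water displaces by SN2 with loss of N2 (acid hydrolysis of a diazoketone to an α-hydroxy ketone). The aryl benzyl ether survives dilute acid.

**Step 4**
Reactants: **3** enal (1.0 equiv); **7** α-hydroxy ketone (1.5 equiv); **8** (R)-α,α-diphenylprolinol TMS ether (20 mol%)
Product: **9** (3R,4S,5R)-3-[4-(benzyloxy)-3-methoxybenzyl]-5-[4-(benzyloxy)-3-methoxyphenyl]-3-hydroxytetrahydrofuran-4-carbaldehyde (not isolated; carried on directly)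
Conditions: **8** (20 mol%), PhCO2H (20 mol%), PhMe, rt, 72 h
Reagents that add atoms: none (the catalyst and acid co-catalyst are not incorporated)
Why: Proposed new method: the iminium ion of **3** with **8** is attacked at Cβ by the primary OH of **7** (oxa-Michael), and catalyst control sets C7 as R. The resulting enamine then closes onto the ketone of the same chain by a 5-exo aldol, which sets C8 trans to the aryl group and creates the tertiary carbinol C8′. Hydrolysis releases the aldehyde **9**. The closest known reactions are the amine-catalysed sulfa-Michael/aldol of 1,4-dithiane-2,5-diol with enals, the oxa-Michael/aldol of salicylaldehydes with enals, and intramolecular enamine–ketone aldols. The new element is an α-hydroxy ketone acting as both O-nucleophile and ketone acceptor. The bulky diarylprolinol ether does not form an enamine with the ketone, so it engages only the enal.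

**Step 5**
Reactant: **9** crude β-hydroxy aldehyde from Step 4, same pot
Product: **10** (3R,4S,5R)-3-[4-(benzyloxy)-3-methoxybenzyl]-5-[4-(benzyloxy)-3-methoxyphenyl]-4-(hydroxymethyl)tetrahydrofuran-3-ol (bis-benzyl ether of the target)
Conditions: dilute with MeOH, NaBH4 (3 equiv), 0 °C, 30 min; aq. NH4Cl work-up; chromatography to remove any 8′-epimer
Reagents that add atoms: none (NaBH4 adds only H)
Why: Chemoselective aldehyde reduction traps the retro-aldol-prone β-hydroxy aldehyde as the stable primary alcohol. No stereocentre is touched, because the aldehyde α-carbon C8 is not epimerised under the cold, short reduction.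

**Step 6**
Reactant: **10**
Product: **11** 8′-hydroxylariciresinol (target)
Conditions: H2 (1 atm), 10% Pd/C, EtOAc/EtOH 1:1, rt, 2–3 h (monitor by TLC)
Reagents that add atoms: none (H2 adds only H; the two benzyl groups leave as toluene)
Why: Catalytic hydrogenolysis cleaves the two phenolic benzyl ethers, and the THF ring, tertiary alcohol and stereocentres are untouched under these mild, monitored conditions.

## Compound list
1 | 4-benzyloxy-3-methoxybenzaldehyde | COc1cc(C=O)ccc1OCc1ccccc1 | starting material
2 | (triphenylphosphoranylidene)acetaldehyde | O=CC=P(c1ccccc1)(c1ccccc1)c1ccccc1 | starting material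
3 | (E)-3-(4-benzyloxy-3-methoxyphenyl)propenal | COc1cc(/C=C/C=O)ccc1OCc1ccccc1 | intermediate
4 | 4-benzyloxy-3-methoxyphenylacetic acid | COc1cc(CC(=O)O)ccc1OCc1ccccc1 | starting material
5 | trimethylsilyldiazomethane | C[Si](C)(C)C=[N+]=[N-] | starting material
6 | 1-diazo-3-(4-benzyloxy-3-methoxyphenyl)propan-2-one | COc1cc(CC(=O)C=[N+]=[N-])ccc1OCc1ccccc1 | intermediate
7 | 1-(4-benzyloxy-3-methoxyphenyl)-3-hydroxypropan-2-one | COc1cc(CC(=O)CO)ccc1OCc1ccccc1 | intermediate
8 | (R)-α,α-diphenylprolinol trimethylsilyl ether (organocatalyst) | C[Si](C)(C)OC(c1ccccc1)(c1ccccc1)[C@H]1CCCN1 | starting material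
9 | (3R,4S,5R)-3-(4-benzyloxy-3-methoxybenzyl)-5-(4-benzyloxy-3-methoxyphenyl)-3-hydroxytetrahydrofuran-4-carbaldehyde | COc1cc(C[C@]2(O)CO[C@@H](c3ccc(OCc4ccccc4)c(OC)c3)[C@@H]2C=O)ccc1OCc1ccccc1 | intermediate (telescoped, not isolated)
10 | protected diol (bis-benzyl ether of target) | COc1cc(C[C@]2(O)CO[C@@H](c3ccc(OCc4ccccc4)c(OC)c3)[C@@H]2CO)ccc1OCc1ccccc1 | intermediate
11 | 8′-hydroxylariciresinol | COc1cc(C[C@]2(O)CO[C@@H](c3ccc(O)c(OC)c3)[C@@H]2CO)ccc1O | target

**Total steps:** 6 (Step 4 and Step 5 are run in one pot). **Longest linear sequence:** 5 (4 → 6 → 7 → 9 → 10 → 11).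

## Three steps most likely to fail
1. **Step 4 (proposed new cascade).** Oxa-Michael addition of the OH of **7** to the electron-rich enal iminium may be slow or reversible, and the C8′ configuration may come out as an epimeric mixture. Fallback (known chemistry, different approach): an acyclic route.
   - Enantioselective crotylboration-type allylation of aldehyde **1** with a β-(4-benzyloxy-3-methoxybenzyl)-γ-(silyloxymethyl)allylboron reagent sets C7 and C8.
   - Directed dihydroxylation of the resulting 1,1-disubstituted alkene sets C8′.
   - Selective primary tosylation and base-mediated 5-exo O-alkylation by the benzylic OH closes the THF, with retention at C7.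
2. **Step 3 (diazoketone hydrolysis).** Yields may be low because of competing decomposition and dimerisation. Fallback: add 4-BnO-3-MeO-benzylmagnesium chloride to the TBS-glycolic Weinreb amide, then remove the TBS group with TBAF.
3. **Step 6 (hydrogenolysis).** The benzylic C7–O bond of the THF may be cleaved along with the benzyl ethers. Fallback: carry allyl ethers instead of benzyl ethers through Steps 1–5 (from 4-allyloxy-3-methoxybenzaldehyde and the matching arylacetic acid), and remove them at the end with Pd(PPh3)4/K2CO3 in MeOH, with no hydrogenolysis.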